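The carbocycle is opened at C13–C14, the bond that joins the acetoxy carbon to the lactone γ-carbon. In the target these atoms form a 5-(1-oxyalkyl)butanolide, the retron of a vinylogous aldol reaction: C14 is C5 of a 2-silyloxyfuran that carries the lactone atoms (O, C16, C15, C1) and C13 is the formyl carbon of an (E)-enal at the far end of an epoxyfarnesyl chain. One intramolecular vinylogous Mukaiyama aldol reaction closes the 14-membered ring, builds the oxygenated C13–C14 unit and fixes C14, whose configuration is then relayed to C1. The precursor is a linear 3-(epoxyfarnesyl)furan oxidized at both termini, made from farnesol and 3-bromofuran.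

Key step: step 8

Numbering: cembrane numbering of the target is used for all compounds (C1–C14 ring carbons, C3–C4 epoxide, C13 acetoxy carbon, C14 lactone γ-carbon, C15 lactone α-carbon, C16 lactone carbonyl, C17 exocyclic methylene).

Assumption: the BINOL titanium complex is taken to expose one aldehyde face; the ligand enantiomer is chosen to deliver (13R).

Stereochemical plan: an external hydride adds to the butenolide anti to C13, which gives a cis-fused lactone, whereas the target is trans-fused. The aldol step is therefore aimed at (14R), which sets (1S) in step 9. C14 is then equilibrated to (14S) through the C13 ketone in step 10, and C13 is set last in step 11.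

Step 1
Reactants: 1 (2E,6E)-farnesol
Product: 2 (2S,3S)-2,3-epoxyfarnesol
Conditions: Ti(OiPr)4 (cat.), L-(+)-diethyl tartrate (cat.), t-BuOOH, 4 Å molecular sieves, CH2Cl2, −20 °C
Reagents that add atoms: tert-butyl hydroperoxide, CC(C)(C)OO
Why: Sharpless asymmetric epoxidation, in which the titanium tartrate complex binds the allylic hydroxyl and therefore epoxidizes only the C2=C3 alkene of farnesol, with L-(+)-tartrate selecting the face that gives the (2S,3S)-epoxide that becomes C3 and C4 of the target.

Step 2
Reactants: 2 (2S,3S)-2,3-epoxyfarnesol, 3 3-bromofuran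
Product: 5 3-[(2S,3S)-2,3-epoxyfarnesyl]furan, via epoxyfarnesyl triflate 4 (not isolated)
Conditions: Tf2O, 2,6-lutidine, CH2Cl2, −78 °C; then Li[Cu(3-furyl)2] (from 3, n-BuLi, CuI), THF/Et2O, −78 → −40 °C
Reagents that add atoms: trifluoromethanesulfonic anhydride, O=S(=O)(OS(=O)(=O)C(F)(F)F)C(F)(F)F (its atoms stay only in 4)
Why: Sulfonylation followed by SN2 alkylation of a Gilman cuprate (sp3–sp2 coupling), which should work because the primary triflate beside the epoxide is far more electrophilic toward the soft diarylcuprate at −78 °C than the trisubstituted epoxide, so the furan is joined at C2 and both epoxide stereocenters are untouched.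

Step 3
Reactants: 5 3-[(2S,3S)-2,3-epoxyfarnesyl]furan
Product: 7 γ-hydroxybutenolide, via furan endoperoxide 6 (not isolated)
Conditions: O2, hν, tetraphenylporphyrin (cat.), iPr2NEt, CH2Cl2, −78 °C
Reagents that add atoms: dioxygen, O=O
Why: [4+2] cycloaddition of singlet oxygen to the furan, which at −78 °C is much faster than the ene reaction of the trisubstituted alkenes, followed by amine-induced Kornblum–DeLaMare fragmentation in which the hindered base removes the unhindered bridgehead proton remote from the side chain, so that the carbonyl forms at C16 and the hemiacetal at C14 (an epimer mixture that is removed in step 4).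

Step 4
Reactants: 7 γ-hydroxybutenolide
Product: 8 β-(epoxyfarnesyl)butenolide
Conditions: NaBH4, EtOH, 0 °C; then aq. NaH2PO4 (pH about 5)
Reagents that add atoms: none
Why: Borohydride reduction of the open formyl acrylate tautomer of the pseudo acid and lactonization of the resulting (Z)-4-hydroxy enoate on mild acidification give the butenolide, while epoxide and isolated alkenes are inert to NaBH4.

Step 5
Reactants: 8 β-(epoxyfarnesyl)butenolide
Product: 9 terminal (E)-allylic alcohol
Conditions: SeO2 (cat.), t-BuOOH, salicylic acid (cat.), CH2Cl2, rt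
Reagents that add atoms: tert-butyl hydroperoxide, CC(C)(C)OO
Why: Catalytic SeO2 allylic oxidation (ene reaction then [2,3]-sigmatropic shift) attacks the (E)-methyl group of the terminal, most electron-rich and least hindered trisubstituted alkene, whereas the electron-poor butenolide alkene does not enter the ene step, and the alkene geometry is retained.

Step 6
Reactants: 9 terminal (E)-allylic alcohol
Product: 10 butenolide enal
Conditions: MnO2, CH2Cl2, rt
Reagents that add atoms: none
Why: Chemoselective MnO2 oxidation of the allylic alcohol gives the (E)-enal without touching butenolide, epoxide or the remote alkene.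

Step 7
Reactants: 10 butenolide enal
Product: 11 2-silyloxyfuran enal
Conditions: TBSOTf (1.1 equiv), Et3N, CH2Cl2, −78 → 0 °C; rapid filtration through Et3N-deactivated silica, used at once
Reagents that add atoms: tert-butyldimethylsilyl trifluoromethanesulfonate, CC(C)(C)[Si](C)(C)OS(=O)(=O)C(F)(F)F
Why: Soft enolization with a silyl triflate and an amine silylates the butenolide, whose γ-protons are the most acidic and whose enol form is an aromatic furan, faster than the enal at low temperature, giving the silyl dienol ether needed for the aldol step.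

Step 8
Reactants: 11 2-silyloxyfuran enal
Product: 13 macrocyclic (13R,14R)-hydroxy butenolide, via macrocyclic aldol silyl ether 12 (not isolated)
Conditions: Ti(OiPr)4/BINOL (1:1, 0.5 equiv; ligand of the appropriate handedness for the (13R) product), 4 Å molecular sieves, Et2O, −20 °C, syringe-pump addition of 11 (final about 2 mM); then TBAF, AcOH, THF, 0 °C
Reagents that add atoms: none
Why: The chiral titanium BINOLate activates the enal carbonyl and C5 of the 2-silyloxyfuran (C14) attacks C13 through an open transition state, after which silyl transfer to the aldolate gives 12 and regenerates the Lewis acid, and buffered fluoride then frees the hydroxyl. The closest known reaction is the titanium BINOLate catalysed vinylogous Mukaiyama aldol addition of 2-silyloxyfurans to aldehydes, used here in its intramolecular form. The 14-membered carbocycle closes in a 14-exo-trig mode, and slow addition at high dilution is needed to favour it over intermolecular aldol addition. C13 is controlled by the BINOL ligand, which shields one face of the bound aldehyde, and C14 by the synclinal, Diels–Alder-like arrangement of furan and aldehyde that makes Lewis acid additions of silyloxyfurans threo selective, so that the (13R,14R) isomer should prevail. The step needs attack at C14 instead of C15 (only attack at C14 returns a conjugated butenolide, and C15 is flanked by the side chain) and an intact epoxide, which the weakly Lewis acidic titanium alkoxide should leave untouched. Only the C14 configuration is carried forward, because C13 is reset in steps 10 and 11, so a C13 epimer with the same C14 configuration converges.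

Step 9
Reactants: 13 macrocyclic (13R,14R)-hydroxy butenolide
Product: 14 cis-fused (1S,13R,14R)-hydroxy lactone
Conditions: [(Ph3P)CuH]6, H2O (2 equiv), benzene, rt
Reagents that add atoms: none
Why: Conjugate reduction with a phosphine copper hydride, which is selective for the electron-poor butenolide alkene and delivers hydride to C1 on the face opposite to the C13 substituent at C14, so that the cis-fused lactone with (1S) configuration should form after protonation of the copper enolate at the non-stereogenic C15.

Step 10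
Reactants: 14 cis-fused (1S,13R,14R)-hydroxy lactone
Product: 16 trans-fused (1S,14S)-keto lactone, via cis-fused keto lactone 15 (not isolated)
Conditions: Dess–Martin periodinane, pyridine, CH2Cl2, 0 °C → rt; then DBU (0.2 equiv), CH2Cl2, 0 °C
Reagents that add atoms: none
Why: Dess–Martin oxidation makes C13 a ketone so that the C14 hydrogen becomes acidic, and catalytic DBU then equilibrates C14 by enolization to the thermodynamically preferred trans-4,5-disubstituted lactone, which sets (14S) relative to the fixed C1 and lets both C13 epimers of 14 converge.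

Step 11
Reactants: 16 trans-fused (1S,14S)-keto lactone
Product: 17 trans-fused (1S,13S,14S)-hydroxy lactone
Conditions: (S)-2-methyl-CBS-oxazaborolidine (0.2 equiv), catecholborane, toluene, −78 °C
Reagents that add atoms: none
Why: Corey–Bakshi–Shibata reduction, in which the (S)-oxazaborolidine treats the 2-methylalkenyl group as the large substituent and delivers hydride 1,2 to the enone to give the (13S)-alcohol, the same sense as Felkin–Anh attack anti to the C14–O bond (threo), while catecholborane at −78 °C spares lactone, epoxide and alkenes.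

Step 12
Reactants: 17 trans-fused (1S,13S,14S)-hydroxy lactone
Product: 20 13-deacetyl α-methylene lactone, via Mannich base 18 (not isolated), via ammonium iodide 19 (not isolated)
Conditions: LiN(iPr)2 (3 equiv), THF, −78 °C; CH2=NMe2+ I−, −78 → 0 °C; then MeI, MeOH, rt; then aq. NaHCO3, CH2Cl2, rt
Reagents that add atoms: dimethylmethylideneammonium iodide (Eschenmoser's salt), C=[N+](C)C.[I-]; iodomethane, CI (its atoms stay only in 19)
Why: α-Methylenation by Mannich reaction and Hofmann-type elimination, in which the lithium enolate of the lactone (the hydroxyl is carried as its alkoxide) is aminomethylated at C15 and the quaternized amine is lost by mild base E1cB elimination to the exocyclic alkene, with no stereocenter affected.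

Step 13
Reactants: 20 13-deacetyl α-methylene lactone
Product: 21 target
Conditions: Ac2O, pyridine, DMAP (cat.), CH2Cl2, 0 °C
Reagents that add atoms: acetic anhydride, CC(=O)OC(C)=O
Why: DMAP-catalysed O-acylation of the secondary allylic alcohol proceeds with retention at C13 and under conditions that the α-methylene lactone and the epoxide tolerate.

Compound list

1 | (2E,6E)-farnesol, (2E,6E)-3,7,11-trimethyldodeca-2,6,10-trien-1-ol | OC/C=C(\C)CC/C=C(\C)CCC=C(C)C | starting material
2 | [(2S,3S)-3-[(3E)-4,8-dimethylnona-3,7-dien-1-yl]-3-methyloxiran-2-yl]methanol | OC[C@@H]1O[C@@]1(C)CC/C=C(\C)CCC=C(C)C | intermediate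
3 | 3-bromofuran | Brc1ccoc1 | starting material
4 | [(2S,3S)-3-[(3E)-4,8-dimethylnona-3,7-dien-1-yl]-3-methyloxiran-2-yl]methyl trifluoromethanesulfonate | O=S(=O)(OC[C@@H]1O[C@@]1(C)CC/C=C(\C)CCC=C(C)C)C(F)(F)F | intermediate
5 | 3-{[(2S,3S)-3-[(3E)-4,8-dimethylnona-3,7-dien-1-yl]-3-methyloxiran-2-yl]methyl}furan | c1cc(C[C@@H]2O[C@@]2(C)CC/C=C(\C)CCC=C(C)C)co1 | intermediate
6 | 5-{[(2S,3S)-3-[(3E)-4,8-dimethylnona-3,7-dien-1-yl]-3-methyloxiran-2-yl]methyl}-2,3,7-trioxabicyclo[2.2.1]hept-5-ene (endoperoxide of 5, both bridgehead epimers) | O1C2C(C[C@@H]3O[C@@]3(C)CC/C=C(\C)CCC=C(C)C)=CC1OO2 | intermediate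
7 | 5-hydroxy-4-{[(2S,3S)-3-[(3E)-4,8-dimethylnona-3,7-dien-1-yl]-3-methyloxiran-2-yl]methyl}furan-2(5H)-one (both C5 epimers) | O=C1C=C(C[C@@H]2O[C@@]2(C)CC/C=C(\C)CCC=C(C)C)C(O)O1 | intermediate
8 | 4-{[(2S,3S)-3-[(3E)-4,8-dimethylnona-3,7-dien-1-yl]-3-methyloxiran-2-yl]methyl}furan-2(5H)-one | O=C1C=C(C[C@@H]2O[C@@]2(C)CC/C=C(\C)CCC=C(C)C)CO1 | intermediate
9 | 4-{[(2S,3S)-3-[(3E,7E)-9-hydroxy-4,8-dimethylnona-3,7-dien-1-yl]-3-methyloxiran-2-yl]methyl}furan-2(5H)-one | O=C1C=C(C[C@@H]2O[C@@]2(C)CC/C=C(\C)CC/C=C(\C)CO)CO1 | intermediate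
10 | (2E,6E)-2,6-dimethyl-9-[(2S,3S)-2-methyl-3-[(5-oxo-2,5-dihydrofuran-3-yl)methyl]oxiran-2-yl]nona-2,6-dienal | O=C1C=C(C[C@@H]2O[C@@]2(C)CC/C=C(\C)CC/C=C(\C)C=O)CO1 | intermediate
11 | (2E,6E)-9-[(2S,3S)-3-{[5-(tert-butyldimethylsilyloxy)furan-3-yl]methyl}-2-methyloxiran-2-yl]-2,6-dimethylnona-2,6-dienal | CC(C)(C)[Si](C)(C)Oc1cc(C[C@@H]2O[C@@]2(C)CC/C=C(\C)CC/C=C(\C)C=O)co1 | intermediate
12 | (3S,4S,7E,11E,13R,14R)-13-(tert-butyldimethylsilyloxy)-3,4-epoxy-17-norcembra-1(15),7,11-trien-16,14-olide | O=C1O[C@@H]2C(=C1)C[C@@H]1O[C@@]1(C)CC/C=C(\C)CC/C=C(\C)[C@H]2O[Si](C)(C)C(C)(C)C | intermediate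
13 | (3S,4S,7E,11E,13R,14R)-3,4-epoxy-13-hydroxy-17-norcembra-1(15),7,11-trien-16,14-olide | O=C1O[C@@H]2C(=C1)C[C@@H]1O[C@@]1(C)CC/C=C(\C)CC/C=C(\C)[C@H]2O | intermediate
14 | (1S,3S,4S,7E,11E,13R,14R)-3,4-epoxy-13-hydroxy-17-norcembra-7,11-dien-16,14-olide (cis-fused lactone) | O=C1O[C@@H]2[C@H](C1)C[C@@H]1O[C@@]1(C)CC/C=C(\C)CC/C=C(\C)[C@H]2O | intermediate
15 | (1S,3S,4S,7E,11E,14R)-3,4-epoxy-13-oxo-17-norcembra-7,11-dien-16,14-olide (cis-fused lactone) | O=C1O[C@@H]2[C@H](C1)C[C@@H]1O[C@@]1(C)CC/C=C(\C)CC/C=C(\C)C2=O | intermediate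
16 | (1S,3S,4S,7E,11E,14S)-3,4-epoxy-13-oxo-17-norcembra-7,11-dien-16,14-olide (trans-fused lactone) | O=C1O[C@H]2[C@H](C1)C[C@@H]1O[C@@]1(C)CC/C=C(\C)CC/C=C(\C)C2=O | intermediate
17 | (1S,3S,4S,7E,11E,13S,14S)-3,4-epoxy-13-hydroxy-17-norcembra-7,11-dien-16,14-olide | O=C1O[C@H]2[C@H](C1)C[C@@H]1O[C@@]1(C)CC/C=C(\C)CC/C=C(\C)[C@@H]2O | intermediate
18 | (1S,3S,4S,7E,11E,13S,14S)-17-(dimethylamino)-3,4-epoxy-13-hydroxycembra-7,11-dien-16,14-olide (both C15 epimers) | CN(C)CC1C(=O)O[C@H]2[C@H]1C[C@@H]1O[C@@]1(C)CC/C=C(\C)CC/C=C(\C)[C@@H]2O | intermediate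
19 | trimethylammonium iodide of 18 (N-methylated at the C17 nitrogen) | C[N+](C)(C)CC1C(=O)O[C@H]2[C@H]1C[C@@H]1O[C@@]1(C)CC/C=C(\C)CC/C=C(\C)[C@@H]2O.[I-] | intermediate
20 | (1S,3S,4S,7E,11E,13S,14S)-3,4-epoxy-13-hydroxycembra-7,11,15(17)-trien-16,14-olide | C=C1C(=O)O[C@H]2[C@H]1C[C@@H]1O[C@@]1(C)CC/C=C(\C)CC/C=C(\C)[C@@H]2O | intermediate
21 | (1S,3S,4S,7E,11E,13S,14S)-13-acetoxy-3,4-epoxycembra-7,11,15(17)-trien-16,14-olide | C=C1C(=O)O[C@H]2[C@H]1C[C@@H]1O[C@@]1(C)CC/C=C(\C)CC/C=C(\C)[C@@H]2OC(C)=O | target

Total step count: 13. Longest linear sequence: 13 steps, from farnesol 1; 3-bromofuran 3 enters in step 2.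

Steps most likely to fail

Step 8. Ring closure may lose to intermolecular aldol addition (oligomers) even at high dilution, or the silyl dienol ether may be protodesilylated before it reacts. The furan face may also be selected poorly with respect to the remote epoxide, so that the wrong C14 epimer, and after step 9 the wrong C1 epimer, is carried on. The fallback closes the same bond reductively instead of by an aldol addition; it sets out from 7 and comes back at 13. Compound 7 is opened and esterified with MeI and K2CO3 in DMF to the methyl (Z)-formylacrylate F1. The terminal (E)-methyl group is oxidized with catalytic SeO2 and t-BuOOH to the allylic alcohol F2, and MnO2 gives the dialdehyde F3. SmI2 in THF at high dilution then couples the two formyl groups in an intramolecular pinacol reaction, and the C14 alkoxide of the diol closes onto the cis ester with loss of methanol to give 13 as a mixture of diol isomers. The isomers with (14R) are taken on, the C14 epimers being separated at the stage of 14.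

Step 10. The base may not drive C14 fully to the trans lactone, or it may enolize the enone in a vinylogous sense at C10 or C20 and scramble the C11=C12 geometry. The fallback replaces equilibration by a stereospecific inversion; it sets out from 14 and comes back at 16. Compound 14 is silylated with TBSCl and imidazole to the silyl ether F4, and the lactone is opened with LiOH in aqueous THF to the hydroxy acid F5. Mitsunobu lactonization (PPh3, diisopropyl azodicarboxylate) closes the ring again with inversion at C14 to the trans lactone F6. TBAF then gives the alcohol F7, and Dess–Martin oxidation gives 16 without any base treatment.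

Step 3. Singlet oxygen may undergo the ene reaction with the two trisubstituted alkenes, and the endoperoxide may fragment toward the wrong carbonyl position. The fallback makes the butenolide by ring-closing metathesis without photooxygenation; it sets out from 4, made from 2 as in step 2, and comes back at 8, so that steps 2 to 4 are replaced. The cuprate from 2-bromoallyl tert-butyldimethylsilyl ether (t-BuLi, CuI) displaces the triflate to give the allyl silyl ether F8. TBAF frees the allylic alcohol F9, and acryloyl chloride with Et3N gives the acrylate F10. Ring-closing metathesis with the second-generation Grubbs catalyst, with loss of ethene, then gives butenolide 8.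

Further compounds

F1 | step 8 | methyl (2Z)-3-formyl-4-[(2S,3S)-3-[(3E)-4,8-dimethylnona-3,7-dien-1-yl]-3-methyloxiran-2-yl]but-2-enoate | COC(=O)/C=C(\C=O)C[C@@H]1O[C@@]1(C)CC/C=C(\C)CCC=C(C)C
F2 | step 8 | methyl (2Z)-3-formyl-4-[(2S,3S)-3-[(3E,7E)-9-hydroxy-4,8-dimethylnona-3,7-dien-1-yl]-3-methyloxiran-2-yl]but-2-enoate | COC(=O)/C=C(\C=O)C[C@@H]1O[C@@]1(C)CC/C=C(\C)CC/C=C(\C)CO
F3 | step 8 | methyl (2Z)-3-formyl-4-[(2S,3S)-3-[(3E,7E)-4,8-dimethyl-9-oxonona-3,7-dien-1-yl]-3-methyloxiran-2-yl]but-2-enoate | COC(=O)/C=C(\C=O)C[C@@H]1O[C@@]1(C)CC/C=C(\C)CC/C=C(\C)C=O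
F4 | step 10 | (1S,3S,4S,7E,11E,13R,14R)-13-(tert-butyldimethylsilyloxy)-3,4-epoxy-17-norcembra-7,11-dien-16,14-olide (cis-fused lactone) | O=C1O[C@@H]2[C@H](C1)C[C@@H]1O[C@@]1(C)CC/C=C(\C)CC/C=C(\C)[C@H]2O[Si](C)(C)C(C)(C)C
F5 | step 10 | (1S,3S,4S,7E,11E,13R,14R)-13-(tert-butyldimethylsilyloxy)-3,4-epoxy-14-hydroxy-17-norcembra-7,11-dien-16-oic acid | OC(=O)C[C@@H]1C[C@@H]2O[C@@]2(C)CC/C=C(\C)CC/C=C(\C)[C@@H](O[Si](C)(C)C(C)(C)C)[C@@H]1O
F6 | step 10 | (1S,3S,4S,7E,11E,13R,14S)-13-(tert-butyldimethylsilyloxy)-3,4-epoxy-17-norcembra-7,11-dien-16,14-olide (trans-fused lactone) | O=C1O[C@H]2[C@H](C1)C[C@@H]1O[C@@]1(C)CC/C=C(\C)CC/C=C(\C)[C@H]2O[Si](C)(C)C(C)(C)C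
F7 | step 10 | (1S,3S,4S,7E,11E,13R,14S)-3,4-epoxy-13-hydroxy-17-norcembra-7,11-dien-16,14-olide (trans-fused lactone) | O=C1O[C@H]2[C@H](C1)C[C@@H]1O[C@@]1(C)CC/C=C(\C)CC/C=C(\C)[C@H]2O
F8 | step 3 | tert-butyl[(2-{[(2S,3S)-3-[(3E)-4,8-dimethylnona-3,7-dien-1-yl]-3-methyloxiran-2-yl]methyl}prop-2-en-1-yl)oxy]dimethylsilane | C=C(CO[Si](C)(C)C(C)(C)C)C[C@@H]1O[C@@]1(C)CC/C=C(\C)CCC=C(C)C
F9 | step 3 | 2-{[(2S,3S)-3-[(3E)-4,8-dimethylnona-3,7-dien-1-yl]-3-methyloxiran-2-yl]methyl}prop-2-en-1-ol | C=C(CO)C[C@@H]1O[C@@]1(C)CC/C=C(\C)CCC=C(C)C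
F10 | step 3 | 2-{[(2S,3S)-3-[(3E)-4,8-dimethylnona-3,7-dien-1-yl]-3-methyloxiran-2-yl]methyl}prop-2-en-1-yl prop-2-enoate | C=CC(=O)OCC(=C)C[C@@H]1O[C@@]1(C)CC/C=C(\C)CCC=C(C)C
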